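The runs are calculated from invented constants, and the scatter is random.

If a flask's substrate stops short of zero, what I want to know is how fast it still moves, so I follow the rate and leave the concentrations aside.

all flasks: free catalyst 5.9 mM

| charge | substrate | remark | time |
|---|---|---|---|
| north-east | 1.4 M | run made earlier |  |
| north-west | 2.2 M | run made earlier |  |
| flask | 1.0 M |  | 8.0 min |

- north-east (time / min: substrate / %, product / %): 1.00: 46, 11; 2.00: 42, 11; 3.00: 45, 9; 4.00: 43, 11; 5.00: 44, 11; 6.00: 47, 14
- north-west (time / min: substrate / %, product / %): 0.500: 58, 9; 0.833: 52, 9; 1.33: 44, 14; 2.50: 45, 15; 4.00: 44, 12; 6.00: 42, 13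

(each reading ± 1.5 percentage points)

- a reading or a percentage of product counts all its forms, free or not
- the reaction counts as stopped when no species that holds the substrate changes by six tenths of a point or more over the second half of the time
- what has gone from substrate into another species counts as reacted, even if it can come back

- at 8.0 min, what has stopped the reaction, if anything has (no working catalyst is left / it is still moving / all of the substrate has reacted / forward and back rates have come level)
- how much of the substrate has reacted by 8.0 min
- how much product there is at 8.0 min, in percent of the substrate charged
- amount of product if the flask were left three thousand times as long, in percent of the substrate charged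

Substrate levels off in both runs. The 10 level readings (all of north-east, and north-west from 1.33 min on) average s∞ = 44.2%. A run therefore starts a gap g₀ = 56 percentage points above that level, and the north-west run stands g₁ = 14 points above it at 0.500 min. Replacing that stretch by its mean speed v̄ and mean gap gives

v̄ / ḡ = 0.840 min⁻¹ / 35 points = 2.41 min⁻¹.

That mean gap is too large for a sagging curve, so I check it against the logarithm:

κ = ln(g₀/g₁) / t = 2.79 min⁻¹,

which is higher by a factor 1.16. I keep this κ, worked out from readings with a scatter of 1.5 points each: the relaxation rate, the speed of the substrate per unit of remaining gap.

The speed starts at κg₀ = 1.56 min⁻¹. I take it to fall with the gap, by a factor of two every ln(2)/κ = 0.248 min. I apply no further factor for the charge, and that is an assumption: the mean levels of the north-east and north-west runs differ by 0.75 points, less than the scatter of one reading, but the 1.0 M flask lies below both of their charges. By 4.00 min the gap reckoned this way is 7.8 × 10⁻⁴ points, so in the 1.0 M flask I expect rest by 8.0 min, with 56.0% reacted.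

The forecast says forward and back rates have come level, with 56% reacted (53% to 59%), product 12% (10% to 14.5%) and 12% in the long run (10% to 20%). One of its grounds: “The percentages and the relaxation time (k about 2.5/min) barely change between 1.4 and 2.2 M.” Its rate differs from my κ.

The flask gives forward and back rates have come level, 55.7% reacted, product 12.6%, and 12.6% in the long run.

    substrate + free catalyst ⇌ catalyst intermediate (K = 0.460 L mol⁻¹, k = 990 L mol⁻¹ s⁻¹)
    catalyst intermediate ⇌ free catalyst + product (K = 0.620 M, k = 3.40 s⁻¹)
    crystals ⇌ product, rate k3*(cs3 - [product]) while solid is left; crystals form when [product] > cs3 (solubility = 0.710 M, k = 0.480 s⁻¹)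
    substrate ⇌ dormant form (K = 0.970, k = 0.0220 s⁻¹)
    2 catalyst intermediate ⇌ resting dimer (K = 200 L mol⁻¹, k = 8.40 L mol⁻¹ s⁻¹)

The flask has come to rest: its largest change over the second half is 0 points. By κ, the gap reckoned for 8.0 min is 1.1 × 10⁻⁸ points. Carried with no factor for the charge to the neighbour flask with 0.25 M of substrate, κ again gives rest by 8.0 min, and that neighbour flask stands at 55.7% reacted and product 12.6%. With 7.55 M of substrate, time and all else held, the answer for product has moved by 5 points, which lies outside the forecast's range. At 80.0 min the 1.0 M flask holds substrate 44.3%, with 55.7% reacted and product 12.6%.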